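**Retrosynthetic overview**
1. The last step is hydrogenolysis of a hepta-O-benzyl dimer. The upper 3-OH and 4-H come from syn hydroboration–oxidation of a 4-aryl-2H-chromene anti to its C2 aryl group, so the upper C2 centre fixes C3 and C4 (all-trans, 2R,3S,4R).
2. Key disconnection: the inter-unit C4–C6' bond. The flavanone C4 carbonyl carbon is used with reversed polarity (N-tosylhydrazone → diazoalkane/Pd carbene, a masked C4 vinyl anion) against the aryl bromide of the lower unit; both carbons are electrophilic in their native form.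
3. Lower pyran ring: the C3–C4 bond comes from a nitronate (masked C3 acyl anion) attacking the salicylaldehyde carbonyl in an oxa-Michael/Henry annulation. A reductive Nef step gives the flavan-3-one, and hydrogenation with dynamic kinetic resolution sets the 2,3-cis (2S,3S) unit.
4. Upper flavanone: Rh-catalysed asymmetric 1,4-addition of the catechol arylboronic acid to 7-benzyloxychromone sets C2 (S, aryl alpha).
5. Ring order: the lower pyran ring is built first on the brominated catechol aldehyde; the upper pyran ring is carried in from the chromone and joined afterwards; the upper C3 and C4 centres are set last.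

Assumption: the hand of the chiral catalysts in steps 5 and 8 is assigned by analogy with the closest substrate classes (2-arylcyclohexanones; cyclic enones) and would be checked on the first batch, the mirror-image catalyst being used if the sense were opposite.

**Route**

Step 1
Reactants: 1 3,4-bis(benzyloxy)benzaldehyde
Product: 2 4,5-bis(benzyloxy)-2-bromobenzaldehyde
Conditions: Br2 (1.05 equiv), NaOAc (1.2 equiv), AcOH, rt
Reagents that add atoms: bromine (BrBr)
Why: Electrophilic aromatic bromination goes to the free position para to the 3-benzyloxy group and ortho to CHO, the same site as in the bromination of veratraldehyde.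

Step 2
Reactants: 2 4,5-bis(benzyloxy)-2-bromobenzaldehyde, 3 nitromethane
Product: 4 (E)-1,2-bis(benzyloxy)-4-bromo-5-(2-nitrovinyl)benzene
Conditions: NH4OAc (0.5 equiv), MeNO2 (10 equiv), AcOH, 100 °C
Reagents that add atoms: none
Why: Henry (nitroaldol) condensation followed by dehydration gives the conjugated E-nitroalkene.

Step 3
Reactants: 5 4-(benzyloxy)-2-hydroxybenzaldehyde, 4 (E)-1,2-bis(benzyloxy)-4-bromo-5-(2-nitrovinyl)benzene
Product: 7 racemic 7-(benzyloxy)-2-[4,5-bis(benzyloxy)-2-bromophenyl]-3-nitro-2H-chromene, via nitroaldol adduct 6 (not isolated)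
Conditions: DABCO (0.5 equiv), MeCN, 70 °C
Reagents that add atoms: none
Why: Tandem oxa-Michael/intramolecular Henry/dehydration, in which the phenoxide adds to the nitroalkene and the resulting nitronate, a masked acyl anion for the later C3 ketone, attacks the aldehyde carbon to close ring C of the lower unit; C2 is racemic here and is corrected in step 5.

Step 4
Reactants: 7 racemic 7-(benzyloxy)-2-[4,5-bis(benzyloxy)-2-bromophenyl]-3-nitro-2H-chromene
Product: 8 racemic 7-(benzyloxy)-2-[4,5-bis(benzyloxy)-2-bromophenyl]chroman-3-one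
Conditions: Fe powder (6 equiv), AcOH/H2O (9:1), 80 °C, N2; used at once
Reagents that add atoms: water (O)
Why: Reductive Nef-type conversion, in which Fe/AcOH reduces the conjugated nitroalkene to the enamine/imine stage and this hydrolyses to the ketone, a common route from 3-nitro-2H-chromenes to chroman-3-ones; no stereocentre is set because C2 stays enolisable.

Step 5
Reactants: 8 racemic 7-(benzyloxy)-2-[4,5-bis(benzyloxy)-2-bromophenyl]chroman-3-one
Product: 9 (2S,3S)-7-(benzyloxy)-2-[4,5-bis(benzyloxy)-2-bromophenyl]chroman-3-ol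
Conditions: RuCl2[(S)-Xyl-SDP][(R,R)-DPEN] (1 mol%), KOtBu (20 mol%), H2 (50 atm), iPrOH/toluene, rt
Reagents that add atoms: none
Why: Proposed new method: asymmetric hydrogenation with dynamic kinetic resolution, in which C2 (benzylic, alpha to C=O and to O1) racemises through the enolate under KOtBu while the chiral Ru–H/N–H catalyst reduces one enantiomer by hydride delivery anti to the C2 aryl group to give the 2,3-cis (2S,3S) alcohol; the closest known reaction is the Noyori-type DKR hydrogenation of racemic 2-arylcyclohexanones to cis-2-arylcyclohexanols.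

Step 6
Reactants: 9 (2S,3S)-7-(benzyloxy)-2-[4,5-bis(benzyloxy)-2-bromophenyl]chroman-3-ol
Product: 10 (2S,3S)-3,7-bis(benzyloxy)-2-[4,5-bis(benzyloxy)-2-bromophenyl]chromane
Conditions: NaH (1.3 equiv), BnBr (1.3 equiv), Bu4NI (cat.), DMF, 0 °C to rt
Reagents that add atoms: benzyl bromide (BrCc1ccccc1)
Why: Williamson etherification masks the secondary alcohol, whose alkoxide next to the C–Br bond could otherwise undergo Pd alkoxide beta-hydride elimination in step 9; no stereocentre is touched.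

Step 7
Reactants: 11 7-hydroxy-4H-chromen-4-one
Product: 12 7-(benzyloxy)-4H-chromen-4-one
Conditions: BnBr (1.1 equiv), K2CO3 (1.5 equiv), DMF, 60 °C
Reagents that add atoms: benzyl bromide (BrCc1ccccc1)
Why: Williamson O-benzylation of the acidic 7-OH.

Step 8
Reactants: 12 7-(benzyloxy)-4H-chromen-4-one, 13 [3,4-bis(benzyloxy)phenyl]boronic acid
Product: 14 (2S)-7-(benzyloxy)-2-[3,4-bis(benzyloxy)phenyl]chroman-4-one
Conditions: [RhOH(cod)]2 (1.5 mol%), (S)-MeO-F12-BIPHEP [(S)-2,2'-bis{bis(3,4,5-trifluorophenyl)phosphino}-6,6'-dimethoxybiphenyl] (3.3 mol%), 13 (2 equiv), toluene/H2O (10:1), 30 °C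
Reagents that add atoms: none
Why: Hayashi–Miyaura rhodium-catalysed asymmetric 1,4-addition of an arylboronic acid to a chromone, in which the chiral diphosphine–Rh–aryl species adds to one enantioface of C2=C3 and sets C2 as S (aryl alpha).

Step 9
Reactants: 14 (2S)-7-(benzyloxy)-2-[3,4-bis(benzyloxy)phenyl]chroman-4-one, 15 4-methylbenzenesulfonohydrazide, 10 (2S,3S)-3,7-bis(benzyloxy)-2-[4,5-bis(benzyloxy)-2-bromophenyl]chromane
Product: 18 (2S,3S)-3,7-bis(benzyloxy)-2-{4,5-bis(benzyloxy)-2-[(2S)-7-(benzyloxy)-2-[3,4-bis(benzyloxy)phenyl]-2H-chromen-4-yl]phenyl}chromane, via N-tosylhydrazone 16 (not isolated), via diazoalkane 17 (not isolated)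
Conditions: 14 (1.2 equiv), 15 (1.2 equiv), dioxane, 70 °C, 2 h; then 10 (1.0 equiv), Pd2(dba)3 (2.5 mol%), XPhos (10 mol%), LiOtBu (2.6 equiv), dioxane, 90 °C
Reagents that add atoms: none
Why: Barluenga cross-coupling, in which the C4 carbonyl carbon reacts with reversed polarity: its tosylhydrazone anion releases a diazoalkane whose carbon attacks the arylpalladium bromide formed from 10 to give a Pd carbene, and aryl migration then beta-hydride elimination (only C3–H is available) give the C4-aryl C3=C4 alkene, joining two carbons that are both electrophilic in their native form without touching any stereocentre.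

Step 10
Reactants: 18 (2S,3S)-3,7-bis(benzyloxy)-2-{4,5-bis(benzyloxy)-2-[(2S)-7-(benzyloxy)-2-[3,4-bis(benzyloxy)phenyl]-2H-chromen-4-yl]phenyl}chromane
Product: 20 (2R,3S,4R)-7-(benzyloxy)-2-[3,4-bis(benzyloxy)phenyl]-4-{4,5-bis(benzyloxy)-2-[(2S,3S)-3,7-bis(benzyloxy)chroman-2-yl]phenyl}chroman-3-ol, via alkylborane 19 (not isolated)
Conditions: BH3·THF (3 equiv), THF, 0 °C to rt; then aq NaOH (3 M), 30% H2O2, 0 °C to rt
Reagents that add atoms: hydrogen peroxide (OO)
Why: Hydroboration–oxidation, in which boron adds to the less substituted C3 and hydrogen to the diaryl-substituted C4 in a syn fashion on the face anti to the C2 aryl group, and oxidation with retention gives the 3-OH trans to both aryl groups, i.e. the 2,3-trans-3,4-trans (2R,3S,4R) unit.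

Step 11
Reactants: 20 (2R,3S,4R)-7-(benzyloxy)-2-[3,4-bis(benzyloxy)phenyl]-4-{4,5-bis(benzyloxy)-2-[(2S,3S)-3,7-bis(benzyloxy)chroman-2-yl]phenyl}chroman-3-ol
Product: 21 (2R,3S,4R)-2-(3,4-dihydroxyphenyl)-4-{2-[(2S,3S)-3,7-dihydroxychroman-2-yl]-4,5-dihydroxyphenyl}chromane-3,7-diol (target)
Conditions: H2 (1 atm), Pd(OH)2/C (20 wt%), THF/MeOH (1:1), rt
Reagents that add atoms: none
Why: Hydrogenolysis of the seven benzyl ethers under neutral conditions, as is usual for benzylated flavan-3-ol oligomers, leaves the ring C–O bonds, the C4–aryl bond and all five stereocentres intact.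

**Compound list**
1 | 3,4-bis(benzyloxy)benzaldehyde | O=Cc1ccc(OCc2ccccc2)c(OCc2ccccc2)c1 | starting material
2 | 4,5-bis(benzyloxy)-2-bromobenzaldehyde | O=Cc1cc(OCc2ccccc2)c(OCc2ccccc2)cc1Br | intermediate
3 | nitromethane | C[N+](=O)[O-] | starting material
4 | (E)-1,2-bis(benzyloxy)-4-bromo-5-(2-nitrovinyl)benzene | O=[N+]([O-])/C=C/c1cc(OCc2ccccc2)c(OCc2ccccc2)cc1Br | intermediate
5 | 4-(benzyloxy)-2-hydroxybenzaldehyde | O=Cc1ccc(OCc2ccccc2)cc1O | starting material
6 | 7-(benzyloxy)-2-[4,5-bis(benzyloxy)-2-bromophenyl]-3-nitrochroman-4-ol (nitroaldol adduct; racemic; diastereomer mixture) | OC1c2ccc(OCc3ccccc3)cc2OC(c2cc(OCc3ccccc3)c(OCc3ccccc3)cc2Br)C1[N+](=O)[O-] | intermediate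
7 | racemic 7-(benzyloxy)-2-[4,5-bis(benzyloxy)-2-bromophenyl]-3-nitro-2H-chromene | O=[N+]([O-])C1=Cc2ccc(OCc3ccccc3)cc2OC1c1cc(OCc2ccccc2)c(OCc2ccccc2)cc1Br | intermediate
8 | racemic 7-(benzyloxy)-2-[4,5-bis(benzyloxy)-2-bromophenyl]chroman-3-one | O=C1Cc2ccc(OCc3ccccc3)cc2OC1c1cc(OCc2ccccc2)c(OCc2ccccc2)cc1Br | intermediate
9 | (2S,3S)-7-(benzyloxy)-2-[4,5-bis(benzyloxy)-2-bromophenyl]chroman-3-ol (2,3-cis) | c1ccccc1COc1ccc2c(c1)O[C@@H](c1cc(OCc3ccccc3)c(OCc3ccccc3)cc1Br)[C@@H](O)C2 | intermediate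
10 | (2S,3S)-3,7-bis(benzyloxy)-2-[4,5-bis(benzyloxy)-2-bromophenyl]chromane | c1ccccc1COc1ccc2c(c1)O[C@@H](c1cc(OCc3ccccc3)c(OCc3ccccc3)cc1Br)[C@@H](OCc1ccccc1)C2 | intermediate
11 | 7-hydroxy-4H-chromen-4-one | O=c1ccoc2cc(O)ccc12 | starting material
12 | 7-(benzyloxy)-4H-chromen-4-one | O=c1ccoc2cc(OCc3ccccc3)ccc12 | intermediate
13 | [3,4-bis(benzyloxy)phenyl]boronic acid | OB(O)c1ccc(OCc2ccccc2)c(OCc2ccccc2)c1 | starting material
14 | (2S)-7-(benzyloxy)-2-[3,4-bis(benzyloxy)phenyl]chroman-4-one | O=C1C[C@@H](c2ccc(OCc3ccccc3)c(OCc3ccccc3)c2)Oc2cc(OCc3ccccc3)ccc12 | intermediate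
15 | 4-methylbenzenesulfonohydrazide | Cc1ccc(cc1)S(=O)(=O)NN | starting material
16 | N-tosylhydrazone of 14 | Cc1ccc(cc1)S(=O)(=O)NN=C1C[C@@H](c2ccc(OCc3ccccc3)c(OCc3ccccc3)c2)Oc2cc(OCc3ccccc3)ccc12 | intermediate
17 | (2S)-7-(benzyloxy)-2-[3,4-bis(benzyloxy)phenyl]-4-diazochromane | [N-]=[N+]=C1C[C@@H](c2ccc(OCc3ccccc3)c(OCc3ccccc3)c2)Oc2cc(OCc3ccccc3)ccc12 | intermediate
18 | (2S,3S)-3,7-bis(benzyloxy)-2-{4,5-bis(benzyloxy)-2-[(2S)-7-(benzyloxy)-2-[3,4-bis(benzyloxy)phenyl]-2H-chromen-4-yl]phenyl}chromane | c1ccccc1COc1ccc2c(c1)O[C@@H](c1cc(OCc3ccccc3)c(OCc3ccccc3)cc1C1=C[C@@H](c3ccc(OCc4ccccc4)c(OCc4ccccc4)c3)Oc3cc(OCc4ccccc4)ccc13)[C@@H](OCc1ccccc1)C2 | intermediate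
19 | C3 alkylborane of 18 (boron on the face anti to the upper C2 aryl group; 2,3-trans-3,4-trans) | c1ccccc1COc1ccc2c(c1)O[C@@H](c1cc(OCc3ccccc3)c(OCc3ccccc3)cc1[C@@H]1c3ccc(OCc4ccccc4)cc3O[C@H](c3ccc(OCc4ccccc4)c(OCc4ccccc4)c3)[C@H]1B)[C@@H](OCc1ccccc1)C2 | intermediate
20 | (2R,3S,4R)-7-(benzyloxy)-2-[3,4-bis(benzyloxy)phenyl]-4-{4,5-bis(benzyloxy)-2-[(2S,3S)-3,7-bis(benzyloxy)chroman-2-yl]phenyl}chroman-3-ol | c1ccccc1COc1ccc2c(c1)O[C@@H](c1cc(OCc3ccccc3)c(OCc3ccccc3)cc1[C@@H]1c3ccc(OCc4ccccc4)cc3O[C@H](c3ccc(OCc4ccccc4)c(OCc4ccccc4)c3)[C@H]1O)[C@@H](OCc1ccccc1)C2 | intermediate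
21 | (2R,3S,4R)-2-(3,4-dihydroxyphenyl)-4-{2-[(2S,3S)-3,7-dihydroxychroman-2-yl]-4,5-dihydroxyphenyl}chromane-3,7-diol; fisetinidol-(4α→6')-ent-epifisetinidol; CNP0244903.4 | Oc1ccc2c(c1)O[C@@H](c1cc(O)c(O)cc1[C@@H]1c3ccc(O)cc3O[C@H](c3ccc(O)c(O)c3)[C@H]1O)[C@@H](O)C2 | target

**Step count and risks**
Total step count: 11. Longest linear sequence: 9 steps (steps 1–6, then 9–11); the flavanone branch (steps 7–8) joins at step 9.

The three steps most likely to fail are 9, 5 and 4.

Step 9. The ortho-substituted, electron-rich aryl bromide may react slowly, so a Bamford–Stevens 1,2-hydrogen shift of diazoalkane 17 to the unarylated flav-3-ene can compete. At 90 °C with LiOtBu the 2-aryl-2H-chromene could also lose C2 integrity, by electrocyclic ring opening or by isomerisation to the 4H-chromene. The fallback sets out from 10 and 14 and comes back at 18. Bromine–lithium exchange on 10 (n-BuLi, THF, −78 °C), transmetalation with CeCl3 and 1,2-addition of the weakly basic aryl cerium reagent to ketone 14 give the tertiary alcohol (2S)-7-(benzyloxy)-2-[3,4-bis(benzyloxy)phenyl]-4-{4,5-bis(benzyloxy)-2-[(2S,3S)-3,7-bis(benzyloxy)chroman-2-yl]phenyl}chroman-4-ol F3 as a C4 epimer mixture. Dehydration with Burgess reagent (benzene, 50 °C, no acid) then gives 18.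

Step 5. The flavan-3-one is sensitive to base and air, this catalyst class has not been used on 2-arylchroman-3-ones, and the enantiofacial sense rests on analogy. The fallback sets out from 8 and comes back at 9. LiBH(s-Bu)3 with LiBr (THF, −78 °C) reduces 8 from the face anti to the aryl group to the racemic cis alcohol, that is 9 together with its enantiomer (2R,3R)-7-(benzyloxy)-2-[4,5-bis(benzyloxy)-2-bromophenyl]chroman-3-ol F2. Preparative chiral SFC separates the two and delivers 9.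

Step 4. Fe/AcOH may over-reduce to the 3-amine or cleave the alpha-aryloxy C–O bond, and the ketone is labile. The fallback sets out from 7 and comes back at 8. NaBH4 (THF/MeOH, 0 °C) reduces the nitroalkene in a conjugate sense to racemic 7-(benzyloxy)-2-[4,5-bis(benzyloxy)-2-bromophenyl]-3-nitrochromane F1. A Nef reaction through the nitronate (NaOMe, MeOH, then buffered aqueous TiCl3/NH4OAc, 0 °C) then gives 8.

**Further compounds**
F1 | step 4 | racemic 7-(benzyloxy)-2-[4,5-bis(benzyloxy)-2-bromophenyl]-3-nitrochromane (C2/C3 diastereomer mixture) | O=[N+]([O-])C1Cc2ccc(OCc3ccccc3)cc2OC1c1cc(OCc2ccccc2)c(OCc2ccccc2)cc1Br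
F2 | step 5 | (2R,3R)-7-(benzyloxy)-2-[4,5-bis(benzyloxy)-2-bromophenyl]chroman-3-ol (enantiomer of 9) | c1ccccc1COc1ccc2c(c1)O[C@H](c1cc(OCc3ccccc3)c(OCc3ccccc3)cc1Br)[C@H](O)C2
F3 | step 9 | (2S)-7-(benzyloxy)-2-[3,4-bis(benzyloxy)phenyl]-4-{4,5-bis(benzyloxy)-2-[(2S,3S)-3,7-bis(benzyloxy)chroman-2-yl]phenyl}chroman-4-ol (C4 epimer mixture) | c1ccccc1COc1ccc2c(c1)O[C@@H](c1cc(OCc3ccccc3)c(OCc3ccccc3)cc1C1(O)C[C@@H](c3ccc(OCc4ccccc4)c(OCc4ccccc4)c3)Oc3cc(OCc4ccccc4)ccc13)[C@@H](OCc1ccccc1)C2
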